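Remark on the chemistry: ring carbons are labelled C1–C10 in the guaiane manner (C4 quaternary, C1 ring-fusion methine, C5=C6 alkene, C7 side-chain carbon, C9 the carbon that carries oxygen in the key step, C10 methyl-bearing) and C1′ is the benzylic carbon; 5,7-dimethoxycoumarin and 4-methylpent-3-enoic acid are taken as purchasable.

## Analysis of the target

The target is a 2,4-diformylphloroglucinol whose last ring carbon is bonded to a benzylic methine C1′; C1′ also carries an isobutyl group and C4 of a hydroazulene (cyclopentane C1–C5 fused along C1–C5 to a cycloheptene C1, C5–C10). There are five stereocentres. C1′ (R) and the quaternary C4 (R) are contiguous across a rotatable bond. C1 (R) and C10 (R) are vicinal with H1 and H10 cis, and C7 (R) carries the 2-hydroxypropan-2-yl group across the C5=C6 alkene, cis to H1. The sensitive groups are two aryl aldehydes flanked by free phenols, a tertiary alcohol that ionises under acid, a trisubstituted alkene, and an electron-rich arene that makes C1′ prone to ionisation. The hard parts are the C1′/C4 dyad (a quaternary carbon beside a methine bearing a di-ortho-substituted aryl ring), a seven-membered ring with 1,2- and 1,4-related stereocentres, and late functionalisation of the arene without acid. The strategy rests on one feature: C1 and C10 are adjacent and lie two atoms from C5=C6. With a carbonyl on C9, the ring C9–C8–C7–C6–C5–C1–C10 is a cyclohept-4-enone, the product of a [3,3] shift of a tetrahydrofuran (O, C9, C8, C7, C6) that bears an ethylidene group on C9 and the cyclopentene on C6. C1 and C10 then derive from C6 and the enol ether geometry, so the ring stereochemistry reduces to a cis-4,5-disubstituted lactone.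

## Retrosynthetic reasoning

25 to 24: the three O–methyl bonds are cut last. The free diformylphloroglucinol is acidic, chelating and easily oxidised, so it should not be carried. In 24 every methoxy group is ortho or para to a formyl group, which makes thiolate dealkylation feasible under basic conditions that spare the tertiary alcohol and the alkene.

24 to 22 to 21: the two aryl–CHO bonds are cut one at a time. A Lewis-acid formylation is avoided here because it would ionise the tertiary carbinol and attack the alkene. Each remaining ring hydrogen of 21 lies between two methoxy groups, the best case for directed lithiation; the first aldehyde is masked in the flask as 23 during the second lithiation.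

21 to 20: the C–O bond of the carbinol is cut. The isopropenyl group of 20 is a robust carrier of this carbon and is hydrated in the Markovnikov sense by hydrogen-atom transfer; the C5=C6 alkene is trisubstituted and shielded by C4.

20 to 19 to 18 to 17: the C9 oxygen is only needed to drive the ring expansion. It is removed by reduction and radical deoxygenation, which involve neither a cation nor an enolate, so C10 is not at risk.

17 to 16 (key): C1–C10 is cut and C6–O is restored. This turns the cycloheptenone into the 2-ethylidene-5-cyclopentenyl tetrahydrofuran 16. The forward reaction must form the seven-membered ring and set C1 and C10 from C6 and the (Z)-enol ether.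

16 to 15: the C9=C10 bond is cut back to the lactone carbonyl. An ester-type alkylidenation gives the (Z)-enol ether, and the lactone is a stable carrier of the cis relationship.

15 to 9 + 13: the C6–C7 bond is cut, not C5–C6. Adding an alkenyl metal to an α-branched aldehyde would follow the Felkin–Anh sense, which leads to the trans-lactone, and would need an epimerisable α-isopropenyl aldehyde. Transfer of the γ-substituted allyl group of 13 to the enal 9 sets C6 and C7 together; the anti adduct 14 is the cis-lactone after ring closure.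

13 to 12 to 11 to 10: the allyl boronate comes from the acid by esterification, (E)-selective allylic oxidation of the prenyl-type terminus and borylation.

9 to 8 to 7: the C5–C6 bond is cut to the enol triflate of the cyclopentanone. Enolisation can only occur toward C1 because C4 is quaternary.

7 to 6 to 5 to 4: the C1–C5 bond is cut. The ring closes by hydroacylation of the allyl group by the aldehyde, which is unmasked from the lactone by reduction and phenol methylation.

4 to 3 to 2 to 1: the C4–allyl, C4–methyl and C1′–isobutyl bonds are cut. The coumarin lactone is the template: conjugate addition sets C1′, and two enolate alkylations anti to the isobutyl group set C4. Methyl goes in first and allyl second, so allyl ends trans to isobutyl. The lactone oxygen becomes the third phenol oxygen.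

## Alternatives that were turned down

Alternative 1: The arene is disconnected at two ring C–C bonds. In the forward step the cyclobutenone A2 is heated with the siloxyalkyne A3; a vinylketene forms, adds to the alkyne, and ring opening and 6π-electrocyclisation give the phenol A1.
- For: the hindered aryl–C1′ bond is never made by substitution, and the three oxygens arrive differentiated (OH, OEt, OSi). On these two points it is stronger than the chosen route, which needs a conjugate addition to an electron-rich coumarin and late lithiations.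
- Against: A1 contains only a ketal-protected cyclopentanone. The seven-membered ring and C1, C7 and C10 would all remain to be built with an electron-rich phenol present. A3 needs the same C1′/C4 dyad, now with a propargylic centre, so the hardest stereochemical problem is not eased.
- Comparison: the benzannulation closes a ring that can be bought and sets no stereocentre. The Claisen route closes the ring that is difficult and sets two stereocentres in the same step.

Alternative 2: The five-membered ring is disconnected at C4–C5. Lewis-acid activation of the cross-conjugated dienone A5 would trigger a conrotatory Nazarov closure, and proton loss would give the enone A4.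
- For: it is convergent, and C7 and C10 come from a chiral-pool cycloheptene. On the origin of C7 and C10 it is stronger than the chosen route, which sets C7 by a catalytic allyl transfer and C10 in the rearrangement.
- Against: the closure must form the quaternary C4 at a fully substituted terminus bearing the bulky benzylic arm, and its torquoselectivity would rest only on the adjacent acyclic C1′. The oxyallyl cation would be generated beside a trimethoxyarene and an isopropenyl group, both good cation traps. A4 carries the ketone at C2 and the alkene at C1=C5, so the C2 oxygen must be removed, the alkene moved to C5=C6 and C1 created by a reduction of uncertain facial sense.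
- Comparison: the chosen strategy obtains C1 by chirality transfer and places the alkene correctly without further steps.

Alternative 3: The cycloheptene is disconnected at C5=C6. A ruthenium carbene of the second-generation chelated type would join the C5 methylidene and the C7 vinyl group of the diene A7 with loss of ethylene, giving A6.
- For: the conditions are neutral and tolerate the tertiary alcohol, and A6 is identical with compound 21 of the chosen route. After the key step it is therefore stronger: nothing has to be deoxygenated or hydrated.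
- Against: the metathesis creates no stereocentre. All five must be present in A7, three of them (C1, C10, C7) on an open chain, which needs a long linear sequence. The reacting methylidene is 1,1-disubstituted and neopentyl and must form a trisubstituted alkene in a seven-membered ring, so closure would be slow and oligomerisation would compete.
- Comparison: the chosen strategy pays three steps to remove the C9 oxygen but obtains the ring, C1 and C10 from two stereocentres set by one allyl transfer.

Key step: step 14

## Route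

Step 1
Reactants: 1 5,7-dimethoxy-2H-chromen-2-one (5,7-dimethoxycoumarin)
Product: 2 (4R)-5,7-dimethoxy-4-(2-methylpropyl)-3,4-dihydro-2H-chromen-2-one
Conditions: i-BuMgBr (1.5 equiv), CuBr·SMe2 (5 mol %), (R)-1-[(S_p)-2-(dicyclohexylphosphino)ferrocenyl]ethyldiphenylphosphine (6 mol %; the ligand enantiomer is chosen that gives the 4R lactone), t-BuOMe, −75 °C; 1 M HCl
Reagents that add atoms: isobutylmagnesium bromide, CC(C)C[Mg]Br
Why: Copper-catalysed asymmetric conjugate addition of a Grignard reagent to a coumarin; the chiral diphosphine–copper complex selects the face of C4 and so sets C1′, and copper catalysis at low temperature should suppress attack at the lactone carbonyl.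

Step 2
Reactants: 2 (4R)-5,7-dimethoxy-4-(2-methylpropyl)-3,4-dihydro-2H-chromen-2-one
Product: 3 (3R,4R)-5,7-dimethoxy-3-methyl-4-(2-methylpropyl)-3,4-dihydro-2H-chromen-2-one
Conditions: LiN(i-Pr)2 (1.1 equiv), THF, −78 °C; MeI, −78 → −40 °C
Reagents that add atoms: iodomethane, CI
Why: Lactone enolate alkylation; the methyl group should enter trans to the pseudoaxial isobutyl group, but this centre is re-enolised in step 3, so its configuration is of no consequence.

Step 3
Reactants: 3 (3R,4R)-5,7-dimethoxy-3-methyl-4-(2-methylpropyl)-3,4-dihydro-2H-chromen-2-one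
Product: 4 (3R,4S)-5,7-dimethoxy-3-methyl-4-(2-methylpropyl)-3-(prop-2-en-1-yl)-3,4-dihydro-2H-chromen-2-one
Conditions: LiN(i-Pr)2 (1.2 equiv), THF/DMPU, −78 °C; allyl bromide, −78 → −30 °C
Reagents that add atoms: allyl bromide, C=CCBr
Why: Second enolate alkylation; the isobutyl group on C1′ is held pseudoaxial by the peri methoxy group and shields one face of the planar enolate, so the allyl group should enter anti to it and fix the quaternary C4 with methyl cis and allyl trans to isobutyl.

Step 4
Reactants: 4 (3R,4S)-5,7-dimethoxy-3-methyl-4-(2-methylpropyl)-3-(prop-2-en-1-yl)-3,4-dihydro-2H-chromen-2-one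
Product: 5 (3R,4S)-5,7-dimethoxy-3-methyl-4-(2-methylpropyl)-3-(prop-2-en-1-yl)-3,4-dihydro-2H-chromen-2-ol (both C2 epimers)
Conditions: i-Bu2AlH (1.1 equiv), CH2Cl2, −78 °C; aq. KNaC4H4O6
Reagents that add atoms: none
Why: Partial reduction of an aryl lactone to the lactol at low temperature, where the tetrahedral aluminium alkoxide does not collapse; the anomeric centre is lost in the next step.

Step 5
Reactants: 5 (3R,4S)-5,7-dimethoxy-3-methyl-4-(2-methylpropyl)-3-(prop-2-en-1-yl)-3,4-dihydro-2H-chromen-2-ol
Product: 6 (2R,3S)-2,5-dimethyl-2-(prop-2-en-1-yl)-3-(2,4,6-trimethoxyphenyl)hexanal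
Conditions: MeI (3 equiv), K2CO3 (3 equiv), acetone, 56 °C
Reagents that add atoms: iodomethane, CI
Why: Ring–chain tautomerism of the lactol gives the phenoxide, and its O-methylation (Williamson ether synthesis) traps the open form; the aldehyde is α-quaternary and cannot enolise.

Step 6
Reactants: 6 (2R,3S)-2,5-dimethyl-2-(prop-2-en-1-yl)-3-(2,4,6-trimethoxyphenyl)hexanal
Product: 7 (2R)-2-methyl-2-[(1S)-3-methyl-1-(2,4,6-trimethoxyphenyl)butyl]cyclopentan-1-one
Conditions: [Rh(nbd)(dppe)]BF4 (5 mol %, activated with H2), acetone, 25–40 °C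
Reagents that add atoms: none
Why: Rhodium-catalysed intramolecular hydroacylation of a 4-pentenal: insertion into the formyl C–H bond, insertion of the terminal alkene and reductive elimination form C1–C5 and close the cyclopentanone; the quaternary α-carbon favours closure and no stereocentre is touched.

Step 7
Reactants: 7 (2R)-2-methyl-2-[(1S)-3-methyl-1-(2,4,6-trimethoxyphenyl)butyl]cyclopentan-1-one
Product: 8 (5R)-5-methyl-5-[(1R)-3-methyl-1-(2,4,6-trimethoxyphenyl)butyl]cyclopent-1-en-1-yl trifluoromethanesulfonate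
Conditions: KN(SiMe3)2 (1.2 equiv), THF, −78 °C; PhNTf2 (1.3 equiv), −78 → 0 °C; dilute aq. HCl
Reagents that add atoms: N-phenylbis(trifluoromethanesulfonimide), O=S(=O)(N(c1ccccc1)S(=O)(=O)C(F)(F)F)C(F)(F)F
Why: Enolate O-sulfonylation; only C1 carries α-hydrogens because C4 is quaternary, so a single enol triflate with the C5=C1 double bond is expected.

Step 8
Reactants: 8 (5R)-5-methyl-5-[(1R)-3-methyl-1-(2,4,6-trimethoxyphenyl)butyl]cyclopent-1-en-1-yl trifluoromethanesulfonate
Product: 9 (5R)-5-methyl-5-[(1R)-3-methyl-1-(2,4,6-trimethoxyphenyl)butyl]cyclopent-1-ene-1-carbaldehyde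
Conditions: Pd(OAc)2 (5 mol %), dppp (5 mol %), CO (1 atm), Et3SiH (2 equiv), Et3N (2.5 equiv), DMF, 70 °C
Reagents that add atoms: carbon monoxide, [C-]#[O+]
Why: Palladium-catalysed reductive carbonylation (formylation) of an alkenyl triflate: oxidative addition, CO insertion and hydride transfer from the silane to the acylpalladium species install C6 as the enal.

Step 9
Reactants: 10 4-methylpent-3-enoic acid
Product: 11 methyl 4-methylpent-3-enoate
Conditions: MeI (1.3 equiv), K2CO3 (1.5 equiv), DMF, 25 °C
Reagents that add atoms: iodomethane, CI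
Why: Carboxylate O-alkylation; acid is avoided because this acid lactonises through the tertiary cation, and the mild base at room temperature should leave the β,γ-double bond in place.

Step 10
Reactants: 11 methyl 4-methylpent-3-enoate
Product: 12 methyl (3E)-5-hydroxy-4-methylpent-3-enoate
Conditions: SeO2 (0.2 equiv), t-BuOOH (2.5 equiv), CH2Cl2, 0 → 25 °C
Reagents that add atoms: selenium dioxide (oxygen carrier), O=[Se]=O; tert-butyl hydroperoxide (terminal oxidant), CC(C)(C)OO
Why: Selenium dioxide allylic oxidation (ene reaction, then [2,3]-sigmatropic shift) of a trisubstituted alkene, which occurs at the methyl group trans to the chain on the disubstituted terminus and so gives the (E)-allylic alcohol.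

Step 11
Reactants: 12 methyl (3E)-5-hydroxy-4-methylpent-3-enoate
Product: 13 methyl (3E)-4-methyl-5-(4,4,5,5-tetramethyl-1,3,2-dioxaborolan-2-yl)pent-3-enoate
Conditions: B2pin2 (1.2 equiv), [Pd(MeCN)4](BF4)2 (5 mol %), DMSO/MeOH, 50 °C
Reagents that add atoms: bis(pinacolato)diboron, CC1(C)OB(OC1(C)C)B1OC(C)(C)C(C)(C)O1
Why: Palladium-catalysed borylation of an allylic alcohol through an η3-allyl intermediate that is borylated at the unsubstituted terminus; the more stable syn allyl complex should return the (E)-allyl boronate.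

Step 12
Reactants: 9 (5R)-5-methyl-5-[(1R)-3-methyl-1-(2,4,6-trimethoxyphenyl)butyl]cyclopent-1-ene-1-carbaldehyde; 13 methyl (3E)-4-methyl-5-(4,4,5,5-tetramethyl-1,3,2-dioxaborolan-2-yl)pent-3-enoate
Product: 15 (4S,5S)-5-{(5R)-5-methyl-5-[(1R)-3-methyl-1-(2,4,6-trimethoxyphenyl)butyl]cyclopent-1-en-1-yl}-4-(prop-1-en-2-yl)oxolan-2-one, via hydroxy ester 14 (not isolated)
Conditions: (S)-TRIP [(S)-3,3′-bis(2,4,6-triisopropylphenyl)-1,1′-binaphthyl-2,2′-diyl hydrogen phosphate] (10 mol %), 4 Å MS, toluene, −30 → 0 °C; aq. NaHCO3; then PPTS (10 mol %), CH2Cl2, 35 °C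
Reagents that add atoms: none
Why: Chiral phosphoric acid-catalysed allylboration through a closed chair (Zimmerman–Traxler) transition state in which the (E)-γ-substituent is equatorial, so the anti adduct 14 should form and close to the cis-lactone with loss of methanol. The acid enantiomer is chosen to deliver the allyl group to the Si face of the formyl group, which in the s-trans enal is also the open face (methyl side of C4, away from the benzylic arm), so catalyst and substrate should reinforce each other in setting C6 (S) and C7 (S).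

Step 13
Reactants: 15 (4S,5S)-5-{(5R)-5-methyl-5-[(1R)-3-methyl-1-(2,4,6-trimethoxyphenyl)butyl]cyclopent-1-en-1-yl}-4-(prop-1-en-2-yl)oxolan-2-one
Product: 16 (2Z,4S,5S)-2-ethylidene-5-{(5R)-5-methyl-5-[(1R)-3-methyl-1-(2,4,6-trimethoxyphenyl)butyl]cyclopent-1-en-1-yl}-4-(prop-1-en-2-yl)oxolane
Conditions: TiCl4 (4 equiv), TMEDA (8 equiv), Zn (9 equiv), PbCl2 (cat.), CH3CHBr2 (2.2 equiv), THF, 0 → 25 °C; Et3N, aq. K2CO3; basic alumina
Reagents that add atoms: 1,1-dibromoethane, CC(Br)Br
Why: Takai–Utimoto alkylidenation of an ester-type carbonyl by the low-valent titanium ethylidene reagent; esters give (Z)-enol ethers (new alkyl group syn to the ether oxygen), here also the less strained isomer, and the amine-buffered work-up keeps the acid-labile exocyclic enol ether intact.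

Step 14
Reactants: 16 (2Z,4S,5S)-2-ethylidene-5-{(5R)-5-methyl-5-[(1R)-3-methyl-1-(2,4,6-trimethoxyphenyl)butyl]cyclopent-1-en-1-yl}-4-(prop-1-en-2-yl)oxolane
Product: 17 (1R,3aR,4S,7R)-1,4-dimethyl-1-[(1R)-3-methyl-1-(2,4,6-trimethoxyphenyl)butyl]-7-(prop-1-en-2-yl)-2,3,3a,4,6,7-hexahydroazulen-5(1H)-one
Conditions: degassed toluene (0.02 M), 2,6-di-tert-butylpyridine (5 mol %), base-washed sealed tube, 160 °C
Reagents that add atoms: none
Why: Heating should trigger a concerted, suprafacial [3,3]-sigmatropic (Claisen) shift of the allyl vinyl ether C10=C9–O–C6–C5=C1: C10–C1 forms as C6–O breaks, C5=C6 appears and C9 becomes the ketone. The closest known reaction type is the thermal ring enlargement of 2-alkylidene-5-alkenyl tetrahydrofurans to cyclohept-4-enones. The seven-membered carbocycle (C9–C8–C7–C6–C5–C1–C10) is closed not by an end-on cyclisation but by this bond reorganisation within a six-membered chair array bridged by C7–C8 (a bicyclo[3.2.1]-like transition state); a boat is excluded because only the chair lets C1 lie over C7 with the breaking C6–O bond aligned with the cyclopentene π system, as the cis ring alkene demands. C1 is set by chirality transfer from C6: the oxygen leaves and C10 enters on the same face of the C6–C5–C1 allyl unit, which is the methyl face of C4, away from the benzylic arm. C10 is set by the (Z)-geometry of the enol ether together with the fact that only the ring face bearing the cyclopentenyl group can be reached, so its methyl group ends trans to H1 (an E-enol ether would give the C10 epimer). C7 is not touched and ends with its isopropenyl group cis to H1. The step therefore needs an intact (Z)-exocyclic enol ether and the cis-4,5-disubstituted ring; acid is excluded to prevent Z/E equilibration or migration of the double bond into the ring, and the irreversible formation of the carbonyl group should drain any reversible Cope shift of the cis-dialkenyl pair.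

Step 15
Reactants: 17 (1R,3aR,4S,7R)-1,4-dimethyl-1-[(1R)-3-methyl-1-(2,4,6-trimethoxyphenyl)butyl]-7-(prop-1-en-2-yl)-2,3,3a,4,6,7-hexahydroazulen-5(1H)-one
Product: 18 (1R,3aR,4S,7R)-1,4-dimethyl-1-[(1R)-3-methyl-1-(2,4,6-trimethoxyphenyl)butyl]-7-(prop-1-en-2-yl)-1,2,3,3a,4,5,6,7-octahydroazulen-5-ol (both C5 epimers)
Conditions: NaBH4, MeOH/THF, −20 → 0 °C
Reagents that add atoms: none
Why: Hydride reduction of the ketone at low temperature, before the α-stereocentre C10 can epimerise; the configuration of the carbinol is irrelevant because the oxygen is removed.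

Step 16
Reactants: 18 (1R,3aR,4S,7R)-1,4-dimethyl-1-[(1R)-3-methyl-1-(2,4,6-trimethoxyphenyl)butyl]-7-(prop-1-en-2-yl)-1,2,3,3a,4,5,6,7-octahydroazulen-5-ol
Product: 19 O-{(1R,3aR,4S,7R)-1,4-dimethyl-1-[(1R)-3-methyl-1-(2,4,6-trimethoxyphenyl)butyl]-7-(prop-1-en-2-yl)-1,2,3,3a,4,5,6,7-octahydroazulen-5-yl} S-methyl carbonodithioate
Conditions: NaH (2 equiv), THF, 0 → 25 °C; CS2; MeI
Reagents that add atoms: carbon disulfide, S=C=S; iodomethane, CI
Why: Xanthate formation from the sodium alkoxide, carbon disulfide and iodomethane; no other group in 18 reacts with these reagents.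

Step 17
Reactants: 19 O-{(1R,3aR,4S,7R)-1,4-dimethyl-1-[(1R)-3-methyl-1-(2,4,6-trimethoxyphenyl)butyl]-7-(prop-1-en-2-yl)-1,2,3,3a,4,5,6,7-octahydroazulen-5-yl} S-methyl carbonodithioate
Product: 20 (1R,3aR,4R,7R)-1,4-dimethyl-1-[(1R)-3-methyl-1-(2,4,6-trimethoxyphenyl)butyl]-7-(prop-1-en-2-yl)-1,2,3,3a,4,5,6,7-octahydroazulene
Conditions: Bu3SnH (1.5 equiv), AIBN (0.1 equiv), toluene, 110 °C
Reagents that add atoms: none
Why: Barton–McCombie deoxygenation; the secondary C9 radical can reach the two alkenes only through four-membered or 5-endo closures, so hydrogen transfer from the stannane should be the only outcome and C10 is left untouched.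

Step 18
Reactants: 20 (1R,3aR,4R,7R)-1,4-dimethyl-1-[(1R)-3-methyl-1-(2,4,6-trimethoxyphenyl)butyl]-7-(prop-1-en-2-yl)-1,2,3,3a,4,5,6,7-octahydroazulene
Product: 21 2-{(3R,5R,8R,8aR)-3,8-dimethyl-3-[(1R)-3-methyl-1-(2,4,6-trimethoxyphenyl)butyl]-1,2,3,5,6,7,8,8a-octahydroazulen-5-yl}propan-2-ol
Conditions: Co(acac)2 (20 mol %), PhSiH3 (2.5 equiv), O2 (1 atm), THF, 25 °C
Reagents that add atoms: dioxygen, O=O
Why: Mukaiyama hydration: hydrogen-atom transfer from a cobalt hydride to the 1,1-disubstituted alkene gives the tertiary radical, which is trapped by oxygen and reduced to the Markovnikov alcohol; the trisubstituted C5=C6 alkene, flanked by the quaternary C4, should react far more slowly.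

Step 19
Reactants: 21 2-{(3R,5R,8R,8aR)-3,8-dimethyl-3-[(1R)-3-methyl-1-(2,4,6-trimethoxyphenyl)butyl]-1,2,3,5,6,7,8,8a-octahydroazulen-5-yl}propan-2-ol
Product: 22 3-[(1R)-1-{(1R,3aR,4R,7R)-7-(2-hydroxypropan-2-yl)-1,4-dimethyl-1,2,3,3a,4,5,6,7-octahydroazulen-1-yl}-3-methylbutyl]-2,4,6-trimethoxybenzaldehyde
Conditions: n-BuLi (2.5 equiv), TMEDA (2.5 equiv), THF, 0 °C; DMF (4 equiv), 0 → 25 °C; H2O
Reagents that add atoms: N,N-dimethylformamide, CN(C)C=O
Why: Directed ortho-lithiation at a ring position flanked by two methoxy groups, then formylation with a formamide; the first equivalent of base converts the tertiary alcohol into an inert alkoxide, and the two ring positions become the same compound after formylation.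

Step 20
Reactants: 22 3-[(1R)-1-{(1R,3aR,4R,7R)-7-(2-hydroxypropan-2-yl)-1,4-dimethyl-1,2,3,3a,4,5,6,7-octahydroazulen-1-yl}-3-methylbutyl]-2,4,6-trimethoxybenzaldehyde
Product: 24 5-[(1R)-1-{(1R,3aR,4R,7R)-7-(2-hydroxypropan-2-yl)-1,4-dimethyl-1,2,3,3a,4,5,6,7-octahydroazulen-1-yl}-3-methylbutyl]-2,4,6-trimethoxybenzene-1,3-dicarbaldehyde, via dilithium amino alkoxide 23 (not isolated)
Conditions: LiN(Me)CH2CH2NMe2 (2.2 equiv, from the diamine and n-BuLi), THF, −20 °C; n-BuLi (3 equiv), −20 → 0 °C; DMF, 0 → 25 °C; H2O
Reagents that add atoms: N,N-dimethylformamide, CN(C)C=O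
Why: The aldehyde is protected in the flask as an α-amino alkoxide by addition of the lithium amide, the remaining ring hydrogen (again between two methoxy groups) is removed by directed ortho-lithiation, and the aryllithium is formylated; aqueous work-up releases both aldehydes.

Step 21
Reactants: 24 5-[(1R)-1-{(1R,3aR,4R,7R)-7-(2-hydroxypropan-2-yl)-1,4-dimethyl-1,2,3,3a,4,5,6,7-octahydroazulen-1-yl}-3-methylbutyl]-2,4,6-trimethoxybenzene-1,3-dicarbaldehyde
Product: 25 5-[(1R)-1-{(1R,3aR,4R,7R)-7-(2-hydroxypropan-2-yl)-1,4-dimethyl-1,2,3,3a,4,5,6,7-octahydroazulen-1-yl}-3-methylbutyl]-2,4,6-trihydroxybenzene-1,3-dicarbaldehyde (target)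
Conditions: NaSEt (10 equiv), DMF, 110 °C; dilute aq. HCl
Reagents that add atoms: none
Why: Nucleophilic (SN2) dealkylation of aryl methyl ethers by thiolate; each methoxy group is ortho or para to a formyl group, which stabilises the departing phenoxide, and the basic medium leaves the tertiary alcohol, the alkene and all stereocentres untouched.

## Compound list

1 | 5,7-dimethoxy-2H-chromen-2-one | COc1cc(OC)c2ccc(=O)oc2c1 | starting material
2 | (4R)-5,7-dimethoxy-4-(2-methylpropyl)-3,4-dihydro-2H-chromen-2-one | CC(C)C[C@@H]1CC(=O)Oc2cc(OC)cc(OC)c21 | intermediate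
3 | (3R,4R)-5,7-dimethoxy-3-methyl-4-(2-methylpropyl)-3,4-dihydro-2H-chromen-2-one | CC(C)C[C@@H]1[C@@H](C)C(=O)Oc2cc(OC)cc(OC)c21 | intermediate
4 | (3R,4S)-5,7-dimethoxy-3-methyl-4-(2-methylpropyl)-3-(prop-2-en-1-yl)-3,4-dihydro-2H-chromen-2-one | CC(C)C[C@@H]1[C@@](C)(CC=C)C(=O)Oc2cc(OC)cc(OC)c21 | intermediate
5 | (3R,4S)-5,7-dimethoxy-3-methyl-4-(2-methylpropyl)-3-(prop-2-en-1-yl)-3,4-dihydro-2H-chromen-2-ol (C2 epimers) | CC(C)C[C@@H]1[C@@](C)(CC=C)C(O)Oc2cc(OC)cc(OC)c21 | intermediate
6 | (2R,3S)-2,5-dimethyl-2-(prop-2-en-1-yl)-3-(2,4,6-trimethoxyphenyl)hexanal | CC(C)C[C@@H](c1c(OC)cc(OC)cc1OC)[C@@](C)(CC=C)C=O | intermediate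
7 | (2R)-2-methyl-2-[(1S)-3-methyl-1-(2,4,6-trimethoxyphenyl)butyl]cyclopentan-1-one | CC(C)C[C@@H](c1c(OC)cc(OC)cc1OC)[C@@]1(C)CCCC1=O | intermediate
8 | (5R)-5-methyl-5-[(1R)-3-methyl-1-(2,4,6-trimethoxyphenyl)butyl]cyclopent-1-en-1-yl trifluoromethanesulfonate | CC(C)C[C@@H](c1c(OC)cc(OC)cc1OC)[C@@]1(C)CCC=C1OS(=O)(=O)C(F)(F)F | intermediate
9 | (5R)-5-methyl-5-[(1R)-3-methyl-1-(2,4,6-trimethoxyphenyl)butyl]cyclopent-1-ene-1-carbaldehyde | CC(C)C[C@@H](c1c(OC)cc(OC)cc1OC)[C@@]1(C)CCC=C1C=O | intermediate
10 | 4-methylpent-3-enoic acid | CC(C)=CCC(=O)O | starting material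
11 | methyl 4-methylpent-3-enoate | COC(=O)CC=C(C)C | intermediate
12 | methyl (3E)-5-hydroxy-4-methylpent-3-enoate | COC(=O)C/C=C(\C)CO | intermediate
13 | methyl (3E)-4-methyl-5-(4,4,5,5-tetramethyl-1,3,2-dioxaborolan-2-yl)pent-3-enoate | COC(=O)C/C=C(\C)CB1OC(C)(C)C(C)(C)O1 | intermediate
14 | methyl (3S,4S)-4-hydroxy-4-{(5R)-5-methyl-5-[(1R)-3-methyl-1-(2,4,6-trimethoxyphenyl)butyl]cyclopent-1-en-1-yl}-3-(prop-1-en-2-yl)butanoate | CC(C)C[C@@H](c1c(OC)cc(OC)cc1OC)[C@@]1(C)CCC=C1[C@@H](O)[C@@H](CC(=O)OC)C(C)=C | intermediate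
15 | (4S,5S)-5-{(5R)-5-methyl-5-[(1R)-3-methyl-1-(2,4,6-trimethoxyphenyl)butyl]cyclopent-1-en-1-yl}-4-(prop-1-en-2-yl)oxolan-2-one | CC(C)C[C@@H](c1c(OC)cc(OC)cc1OC)[C@@]1(C)CCC=C1[C@H]2OC(=O)C[C@H]2C(C)=C | intermediate
16 | (2Z,4S,5S)-2-ethylidene-5-{(5R)-5-methyl-5-[(1R)-3-methyl-1-(2,4,6-trimethoxyphenyl)butyl]cyclopent-1-en-1-yl}-4-(prop-1-en-2-yl)oxolane | CC(C)C[C@@H](c1c(OC)cc(OC)cc1OC)[C@@]1(C)CCC=C1[C@H]2O/C(=C\C)C[C@H]2C(C)=C | intermediate
17 | (1R,3aR,4S,7R)-1,4-dimethyl-1-[(1R)-3-methyl-1-(2,4,6-trimethoxyphenyl)butyl]-7-(prop-1-en-2-yl)-2,3,3a,4,6,7-hexahydroazulen-5(1H)-one | CC(C)C[C@@H](c1c(OC)cc(OC)cc1OC)[C@@]1(C)CC[C@H]2C1=C[C@H](C(C)=C)CC(=O)[C@H]2C | intermediate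
18 | (1R,3aR,4S,7R)-1,4-dimethyl-1-[(1R)-3-methyl-1-(2,4,6-trimethoxyphenyl)butyl]-7-(prop-1-en-2-yl)-1,2,3,3a,4,5,6,7-octahydroazulen-5-ol (C5 epimers) | CC(C)C[C@@H](c1c(OC)cc(OC)cc1OC)[C@@]1(C)CC[C@H]2C1=C[C@H](C(C)=C)CC(O)[C@H]2C | intermediate
19 | O-{(1R,3aR,4S,7R)-1,4-dimethyl-1-[(1R)-3-methyl-1-(2,4,6-trimethoxyphenyl)butyl]-7-(prop-1-en-2-yl)-1,2,3,3a,4,5,6,7-octahydroazulen-5-yl} S-methyl carbonodithioate | CC(C)C[C@@H](c1c(OC)cc(OC)cc1OC)[C@@]1(C)CC[C@H]2C1=C[C@H](C(C)=C)CC(OC(=S)SC)[C@H]2C | intermediate
20 | (1R,3aR,4R,7R)-1,4-dimethyl-1-[(1R)-3-methyl-1-(2,4,6-trimethoxyphenyl)butyl]-7-(prop-1-en-2-yl)-1,2,3,3a,4,5,6,7-octahydroazulene | CC(C)C[C@@H](c1c(OC)cc(OC)cc1OC)[C@@]1(C)CC[C@H]2C1=C[C@H](C(C)=C)CC[C@H]2C | intermediate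
21 | 2-{(3R,5R,8R,8aR)-3,8-dimethyl-3-[(1R)-3-methyl-1-(2,4,6-trimethoxyphenyl)butyl]-1,2,3,5,6,7,8,8a-octahydroazulen-5-yl}propan-2-ol | CC(C)C[C@@H](c1c(OC)cc(OC)cc1OC)[C@@]1(C)CC[C@H]2C1=C[C@H](C(C)(C)O)CC[C@H]2C | intermediate
22 | 3-[(1R)-1-{(1R,3aR,4R,7R)-7-(2-hydroxypropan-2-yl)-1,4-dimethyl-1,2,3,3a,4,5,6,7-octahydroazulen-1-yl}-3-methylbutyl]-2,4,6-trimethoxybenzaldehyde | CC(C)C[C@@H](c1c(OC)c(C=O)c(OC)cc1OC)[C@@]1(C)CC[C@H]2C1=C[C@H](C(C)(C)O)CC[C@H]2C | intermediate
23 | dilithium salt of the α-amino alkoxide formed from 22 and lithium N,N,N′-trimethylethylenediamide (tertiary alkoxide also lithiated; hemiaminal carbon unassigned) | CC(C)C[C@@H](c1c(OC)c(C(O[Li])N(C)CCN(C)C)c(OC)cc1OC)[C@@]1(C)CC[C@H]2C1=C[C@H](C(C)(C)O[Li])CC[C@H]2C | intermediate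
24 | 5-[(1R)-1-{(1R,3aR,4R,7R)-7-(2-hydroxypropan-2-yl)-1,4-dimethyl-1,2,3,3a,4,5,6,7-octahydroazulen-1-yl}-3-methylbutyl]-2,4,6-trimethoxybenzene-1,3-dicarbaldehyde | CC(C)C[C@@H](c1c(OC)c(C=O)c(OC)c(C=O)c1OC)[C@@]1(C)CC[C@H]2C1=C[C@H](C(C)(C)O)CC[C@H]2C | intermediate
25 | 5-[(1R)-1-{(1R,3aR,4R,7R)-7-(2-hydroxypropan-2-yl)-1,4-dimethyl-1,2,3,3a,4,5,6,7-octahydroazulen-1-yl}-3-methylbutyl]-2,4,6-trihydroxybenzene-1,3-dicarbaldehyde | CC(C)C[C@@H](c1c(O)c(C=O)c(O)c(C=O)c1O)[C@@]1(C)CC[C@H]2C1=C[C@H](C(C)(C)O)CC[C@H]2C | target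

## Step count and least certain steps

Total: 21 steps. Longest linear sequence: 18 steps (steps 1–8, then 12–21); the allyl boronate branch is 3 steps (9–11).

Step 14 (key step). The chair transition state places the isopropenyl group on C7 on the inner side of the bridged array, pressed against H1, so the barrier may be high. At the temperature then required, acid-promoted migration of the exocyclic double bond into the ring or Z/E equilibration of the enol ether could precede the rearrangement and erode C10, and a Cope shift of the cis-dialkenyl pair could divert material. Fallback, from 16 to 18: the enol ether is treated with i-Bu3Al (3 equiv) in CH2Cl2 at −78 → 25 °C. Coordination of aluminium to the ether oxygen promotes the same [3,3] reorganisation as a charge-accelerated process at low temperature, and the resulting ketone is reduced in the flask by β-hydride transfer from an isobutyl group. The alcohol 18 is reached directly and step 15 is skipped.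

Step 1. The two methoxy groups lower the electrophilicity of C4 and the 5-methoxy group crowds it, so attack of the Grignard reagent at the lactone carbonyl and poor facial discrimination may both intervene. Fallback, from 1 to 2: rhodium-catalysed asymmetric conjugate addition of (2-methylprop-1-en-1-yl)boronic acid ([Rh(acac)(C2H4)2] (3 mol %), SEGPHOS of the appropriate hand, dioxane/H2O, 60 °C) should give (4S)-5,7-dimethoxy-4-(2-methylprop-1-en-1-yl)-3,4-dihydro-2H-chromen-2-one F1. Hydrogenation (H2, Pd/C, EtOAc) saturates only the side-chain alkene and gives 2 (the descriptor changes, the geometry does not).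

Step 6. In the crowded neopentyl aldehyde, decarbonylation of the acyl–rhodium hydride and migration of the allyl double bond may outrun alkene insertion. Fallback, from 6 to 8: CH2=CHMgBr (THF, 0 °C) adds to the aldehyde to give (4R,5R)-4,7-dimethyl-4-(prop-2-en-1-yl)-5-(2,4,6-trimethoxyphenyl)oct-1-en-3-ol F2 (both C3 epimers). Ring-closing metathesis with the second-generation Grubbs catalyst RuCl2(H2IMes)(PCy3)(=CHPh) (CH2Cl2, 40 °C) gives (5R)-5-methyl-5-[(1R)-3-methyl-1-(2,4,6-trimethoxyphenyl)butyl]cyclopent-2-en-1-ol F3. Dess–Martin oxidation gives (5R)-5-methyl-5-[(1S)-3-methyl-1-(2,4,6-trimethoxyphenyl)butyl]cyclopent-2-en-1-one F4. Conjugate reduction with LiBH(s-Bu)3 (THF, −78 °C) and trapping of the enolate with PhNTf2 gives the enol triflate 8.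

Step 12. Partial loss of the (E)-geometry of the boronate (made in step 11 through an allylpalladium species) would leak into the syn adduct and hence the trans-lactone. A hindered enal may also react slowly enough for an uncatalysed background reaction to lower facial control. Fallback, from 12 and 9 to 15, which also bypasses step 11: 12 is converted with CBr4/PPh3 (CH2Cl2, 0 °C) into methyl (3E)-5-bromo-4-methylpent-3-enoate F5. A Nozaki–Hiyama allylation of 9 with F5 and CrCl2 (THF, 0 °C) should give the anti adduct 14 whatever the bromide geometry, because the allylchromium species equilibrates to the (E)-form before reacting through a chair; facial selectivity then rests on the substrate bias described in step 12. PPTS closes 14 to 15.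

Step 13. Low-valent titanium may open the allylic lactone reductively, Z-selectivity may be incomplete for a cyclic ester, and the exocyclic enol ether may isomerise on work-up. Fallback, from 15 to 16:
- i-Bu2AlH (CH2Cl2, −78 °C) gives (4S,5S)-5-{(5R)-5-methyl-5-[(1R)-3-methyl-1-(2,4,6-trimethoxyphenyl)butyl]cyclopent-1-en-1-yl}-4-(prop-1-en-2-yl)oxolan-2-ol F6.
- Seyferth–Gilbert homologation with dimethyl (1-diazo-2-oxopropyl)phosphonate (K2CO3, MeOH) gives (1S,2S)-1-{(5R)-5-methyl-5-[(1R)-3-methyl-1-(2,4,6-trimethoxyphenyl)butyl]cyclopent-1-en-1-yl}-2-(prop-1-en-2-yl)pent-4-yn-1-ol F7.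
- C-Methylation of its dianion (n-BuLi, 2.1 equiv, THF/DMPU, then MeI, 1 equiv) gives (1S,2S)-1-{(5R)-5-methyl-5-[(1R)-3-methyl-1-(2,4,6-trimethoxyphenyl)butyl]cyclopent-1-en-1-yl}-2-(prop-1-en-2-yl)hex-4-yn-1-ol F8.
- Gold-catalysed 5-exo-dig hydroalkoxylation (AuCl(PPh3)/AgOTf, 2 mol %, THF, 25 °C) adds the hydroxyl group anti across the alkyne and should give the (Z)-enol ether 16 by mechanism.

## Further compounds

F0 | step 14 | none | none
F1 | step 1 | (4S)-5,7-dimethoxy-4-(2-methylprop-1-en-1-yl)-3,4-dihydro-2H-chromen-2-one | CC(C)=C[C@@H]1CC(=O)Oc2cc(OC)cc(OC)c21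
F2 | step 6 | (4R,5R)-4,7-dimethyl-4-(prop-2-en-1-yl)-5-(2,4,6-trimethoxyphenyl)oct-1-en-3-ol (C3 epimers) | CC(C)C[C@@H](c1c(OC)cc(OC)cc1OC)[C@@](C)(CC=C)C(O)C=C
F3 | step 6 | (5R)-5-methyl-5-[(1R)-3-methyl-1-(2,4,6-trimethoxyphenyl)butyl]cyclopent-2-en-1-ol (C1 epimers) | CC(C)C[C@@H](c1c(OC)cc(OC)cc1OC)[C@@]1(C)CC=CC1O
F4 | step 6 | (5R)-5-methyl-5-[(1S)-3-methyl-1-(2,4,6-trimethoxyphenyl)butyl]cyclopent-2-en-1-one | CC(C)C[C@@H](c1c(OC)cc(OC)cc1OC)[C@@]1(C)CC=CC1=O
F5 | step 12 | methyl (3E)-5-bromo-4-methylpent-3-enoate | COC(=O)C/C=C(\C)CBr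
F6 | step 13 | (4S,5S)-5-{(5R)-5-methyl-5-[(1R)-3-methyl-1-(2,4,6-trimethoxyphenyl)butyl]cyclopent-1-en-1-yl}-4-(prop-1-en-2-yl)oxolan-2-ol (C2 epimers) | CC(C)C[C@@H](c1c(OC)cc(OC)cc1OC)[C@@]1(C)CCC=C1[C@H]2OC(O)C[C@H]2C(C)=C
F7 | step 13 | (1S,2S)-1-{(5R)-5-methyl-5-[(1R)-3-methyl-1-(2,4,6-trimethoxyphenyl)butyl]cyclopent-1-en-1-yl}-2-(prop-1-en-2-yl)pent-4-yn-1-ol | CC(C)C[C@@H](c1c(OC)cc(OC)cc1OC)[C@@]1(C)CCC=C1[C@@H](O)[C@@H](CC#C)C(C)=C
F8 | step 13 | (1S,2S)-1-{(5R)-5-methyl-5-[(1R)-3-methyl-1-(2,4,6-trimethoxyphenyl)butyl]cyclopent-1-en-1-yl}-2-(prop-1-en-2-yl)hex-4-yn-1-ol | CC(C)C[C@@H](c1c(OC)cc(OC)cc1OC)[C@@]1(C)CCC=C1[C@@H](O)[C@@H](CC#CC)C(C)=C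
A1 | alternative 1 | 5-ethoxy-2-[3-methyl-1-(6-methyl-1,4-dioxaspiro[4.4]nonan-6-yl)butyl]-3-[(triisopropylsilyl)oxy]phenol (configuration as in the SMILES) | CC(C)C[C@@H](c1c(O)cc(OCC)cc1O[Si](C(C)C)(C(C)C)C(C)C)[C@@]1(C)CCCC12OCCO2
A2 | alternative 1 | 3-ethoxycyclobut-2-en-1-one | CCOC1=CC(=O)C1
A3 | alternative 1 | triisopropyl{[5-methyl-3-(6-methyl-1,4-dioxaspiro[4.4]nonan-6-yl)hex-1-yn-1-yl]oxy}silane (configuration as in the SMILES) | CC(C)C[C@@H](C#CO[Si](C(C)C)(C(C)C)C(C)C)[C@@]1(C)CCCC12OCCO2
A4 | alternative 2 | hydroazulenone with C2 ketone and C1=C5 alkene, tri-O-methyl aryl group and C7 isopropenyl group (configuration as in the SMILES) | CC(C)C[C@@H](c1c(OC)cc(OC)cc1OC)[C@@]1(C)CC(=O)C2=C1C[C@H](C(C)=C)CC[C@H]2C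
A5 | alternative 2 | cross-conjugated dienone: 1-[7-methyl-4-(prop-1-en-2-yl)cyclohept-1-en-1-yl]-3,6-dimethyl-4-(2,4,6-trimethoxyphenyl)hept-2-en-1-one (configuration as in the SMILES) | CC(C)C[C@@H](c1c(OC)cc(OC)cc1OC)C(C)=CC(=O)C1=CC[C@H](C(C)=C)CC[C@H]1C
A6 | alternative 3 | 2-{(3R,5R,8R,8aR)-3,8-dimethyl-3-[(1R)-3-methyl-1-(2,4,6-trimethoxyphenyl)butyl]-1,2,3,5,6,7,8,8a-octahydroazulen-5-yl}propan-2-ol (same structure as 21) | CC(C)C[C@@H](c1c(OC)cc(OC)cc1OC)[C@@]1(C)CC[C@H]2C1=C[C@H](C(C)(C)O)CC[C@H]2C
A7 | alternative 3 | metathesis diene: 2-methylidenecyclopentane bearing the C4 methyl and benzylic arm and, on C1, a 5-(2-hydroxypropan-2-yl)hept-6-en-2-yl chain (configuration as in the SMILES) | CC(C)C[C@@H](c1c(OC)cc(OC)cc1OC)[C@@]1(C)CC[C@@H](C1=C)[C@H](C)CC[C@H](C=C)C(C)(C)O
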